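Two nucleophiles compete for one intermediate, and I began by comparing how fast each takes it at full charge.

    substrate → intermediate (k1 = 1.0 × 10⁻⁵ s⁻¹)
    first nucleophile + intermediate → target (k2 = 0.015 M⁻¹ s⁻¹)
    second nucleophile + intermediate → other capture product (k3 = 0.0083 M⁻¹ s⁻¹)
    first nucleophile + protic impurity → quenched reagent (k4 = 7.1 × 10⁻⁵ M⁻¹ s⁻¹)
    substrate ⇌ dormant form (K5 = 2.9, k5 = 1.1 × 10⁻⁶ s⁻¹)

| setting | teal | green | ochre | amber | violet |
|---|---|---|---|---|---|
| substrate | 0.10 M | 0.10 M (in portions, 2, over 5.0 d) | 0.10 M (fed, over 5.0 d) | 0.10 M | 0.10 M |
| first nucleophile | 0.250 M (fed, over 5.0 d) | 0.250 M | 0.250 M | 0.250 M (fed, over 12 h) | 0.250 M |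
| second nucleophile | 0.200 M | 0.200 M | 0.200 M | 0.200 M | 0.200 M |
| protic impurity | 0.0300 M | 0.0300 M | 0.0300 M | 0.0300 M | 0.0300 M |
| time | 8.0 d | 8.0 d | 8.0 d | 8.0 d | 8.0 d |
| remark | all else is in the flask from the start; the feed brings no volume worth counting | first portion at the start, last at 5.0 d | all else is in the flask from the start; the feed brings no volume worth counting | all else is in the flask from the start; the feed brings no volume worth counting | everything together at the start |

* the flask with the highest amount of target, in percent of the substrate charged ("all alike" if they lie within 1.5 percentage points) (teal / green / ochre / amber / violet / all alike)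
* final target, as a percentage of the substrate charged, in teal
* final target, as a percentage of the substrate charged, in green
* final target, as a percentage of the substrate charged, in ochre
* final target, as a percentage of the substrate charged, in amber
* final target, as a percentage of the substrate charged, in violet

The capture rates, 0.00375 s⁻¹ for the first nucleophile and 0.00166 s⁻¹ for the second, stand far above the making constant 1.0 × 10⁻⁵ s⁻¹, so I took the intermediate to be in quasi-steady state, with the two captures sharing out whatever forms. I folded this into S, the capture ratio or selectivity factor: the first nucleophile's capture rate at full charge over the second's, 2.26. It means S parts go to target for each part to the other capture product.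

Some substrate leaves sideways, though. Setting the forward step to the dormant form against the making step and ignoring the return, the share ρ reaching intermediate was 90.1%. For violet I committed to 62.4%.

One number was not enough. S assumes the first nucleophile is present during conversion, yet teal's feed of 5.0 d runs longer than substrate's half-life of 0.80 d in violet by its first step alone. So I multiplied S by φ, the mean delivered fraction of the feed while substrate falls at 0.959 d⁻¹: 0.207 in teal, 0.794 in amber. That gave teal 28.7% and amber 57.9%.

Late substrate costs differently: a fraction 0.0563 of what stands at 5.0 d remains unconverted at the end. Green holds half a charge at risk, giving 60.7%; ochre, scaled by the same φ as teal, gives 61.7%. My order put violet first, but ochre trailed by just 0.73 percentage points, inside the margin of 1.5 points.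

The forecast named violet, with teal 28%, green 58%, ochre 58.7%, amber 53.5% and violet 60.5%, holding that “staging the substrate only loses a little to late conversion”. Its amber stood below mine.

The simulation put violet highest at 60.6%, then ochre 58.7%, green 58.0%, amber 54.1% and teal 25.4%. Violet held 31.0% of other capture product, so its ratio read 1.95, below S. Teal's target moved 5 points once second nucleophile reached 0.273 M, a shift that would have left the forecast's teal figure behind. In the neighbour with 0.080 M of second nucleophile, S became 5.65, which gave me 76.6%; the computed flask gave 75.8%.

The constants are invented; the flask was simulated.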